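**Plan**
- Rings: A = pentaoxygenated benzene, B = 1,4-dioxin, C = central benzene, F = furan, D = outer benzene of the dibenzofuran, E = pendant 3,5-dihydroxyphenyl (C1' carries the ether oxygen).
- Enabling feature: ring E has oxygen on C1', C3' and C5' and hydrogen on C2', C4' and C6', so it is an isomer of a 6-methyl-2-pyranon-4-yl group. Cutting C3'–C4' maps C3' onto the lactone carbonyl, C4' onto the methyl carbon and the C5' oxygen onto the ring oxygen.
- Further cuts: the ring A O–C4(pyranone) bond. In ring B, the O–C bond next to the ring A methoxy group (Ullmann), then the O–C bond next to the ring A hydroxyl (SNAr ortho to a formyl group that is the latent hydroxyl). In ring F, the aryl–aryl bond (direct arylation) and the C–O bond (Chan–Lam).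
- Forward order: ring C (5-hydroxyvanillin) and ring D give a diaryl ether, then ring F closes. Ring A is joined and ring B closes. The pyranone is hung on ring A and turned into ring E, and the five methyl ethers fall last.
- Stereochemistry: the target has no stereocentre and no stereogenic axis. Only regiochemistry has to be controlled, through one free phenol per coupling and symmetric partners.

Key step: step 15

Remark: the core that carries the pyranone holds five rings (A, B, C, F, D). "Core-oxy" in a name means this pentamethoxy core bound through its ring A oxygen. Compounds 1, 7, 11 and 19 are taken as purchasable.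

**Step 1**
Reactants: 1 3,4-dihydroxy-5-methoxybenzaldehyde (5-hydroxyvanillin)
Product: 2 4-(benzyloxy)-3-hydroxy-5-methoxybenzaldehyde
Conditions: BnBr (1.0 equiv), NaHCO3, DMF, 40 °C
Reagents that add atoms: benzyl bromide, BrCc1ccccc1
Why: Selective Williamson etherification, in which the 4-OH para to the formyl group is clearly the more acidic hydroxyl, so the weak base ionises only this one and a single equivalent of benzyl bromide caps it, as is well known for 3,4-dihydroxybenzaldehydes.

**Step 2**
Reactants: 2 4-(benzyloxy)-3-hydroxy-5-methoxybenzaldehyde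
Product: 3 4-(benzyloxy)-2-bromo-3-hydroxy-5-methoxybenzaldehyde
Conditions: NBS (1.0 equiv), i-Pr2NH (10 mol%), CH2Cl2, 0 °C
Reagents that add atoms: N-bromosuccinimide, O=C1CCC(=O)N1Br
Why: Amine-catalysed ortho-selective electrophilic bromination of a phenol, in which C2 is ortho to the free 3-OH, para to the 5-OMe and less screened than C6 (whose neighbouring OMe turns its methyl group toward it), in parallel with the C2 bromination of isovanillin.

**Step 3**
Reactants: 3 4-(benzyloxy)-2-bromo-3-hydroxy-5-methoxybenzaldehyde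
Product: 4 4-(benzyloxy)-2-bromo-5-methoxy-3-(methoxymethoxy)benzaldehyde
Conditions: MOMCl, i-Pr2NEt, CH2Cl2, 0 °C to rt
Reagents that add atoms: chloromethyl methyl ether, COCCl
Why: Standard O-alkylation to a MOM acetal masks the hydroxyl that later becomes a dioxin oxygen with a group that cannot migrate, resists base, peracid, Pd and H2, and leaves with acid.

**Step 4**
Reactants: 4 4-(benzyloxy)-2-bromo-5-methoxy-3-(methoxymethoxy)benzaldehyde
Product: 6 4-(benzyloxy)-2-bromo-5-methoxy-3-(methoxymethoxy)phenol, via aryl formate 5 (not isolated)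
Conditions: mCPBA, CH2Cl2, 0 °C to rt; then K2CO3 (cat.), MeOH, rt
Reagents that add atoms: 3-chloroperoxybenzoic acid, OOC(=O)c1cccc(Cl)c1
Why: Baeyer–Villiger oxidation of an electron-rich benzaldehyde, in which the para-alkoxy aryl group migrates in preference to hydrogen, followed by transesterification of the labile formate, as is routine for 3,4,5-trialkoxybenzaldehydes.

**Step 5**
Reactants: 6 4-(benzyloxy)-2-bromo-5-methoxy-3-(methoxymethoxy)phenol; 7 (3,5-dimethoxyphenyl)boronic acid
Product: 8 2-(benzyloxy)-4-bromo-5-(3,5-dimethoxyphenoxy)-1-methoxy-3-(methoxymethoxy)benzene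
Conditions: Cu(OAc)2 (2 equiv), pyridine, 4 Å MS, CH2Cl2, rt
Reagents that add atoms: none
Why: Chan–Lam O-arylation runs at room temperature through a copper aryl formed by transmetalation from boron and therefore leaves the aryl bromide untouched.

**Step 6**
Reactants: 8 2-(benzyloxy)-4-bromo-5-(3,5-dimethoxyphenoxy)-1-methoxy-3-(methoxymethoxy)benzene
Product: 9 2-(benzyloxy)-3,7,9-trimethoxy-1-(methoxymethoxy)dibenzo[b,d]furan
Conditions: Pd(OAc)2 (5 mol%), PCy3·HBF4 (10 mol%), PivOH (30 mol%), K2CO3, DMA, 125 °C
Reagents that add atoms: none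
Why: Intramolecular Pd-catalysed direct arylation (concerted metalation–deprotonation) of a 2-bromophenyl aryl ether is a standard dibenzofuran synthesis, and because both ortho C–H positions of the 3,5-dimethoxyphenoxy ring are equivalent only one closure product is possible.

**Step 7**
Reactants: 9 2-(benzyloxy)-3,7,9-trimethoxy-1-(methoxymethoxy)dibenzo[b,d]furan
Product: 10 3,7,9-trimethoxy-1-(methoxymethoxy)dibenzo[b,d]furan-2-ol
Conditions: H2 (1 atm), 10% Pd/C, EtOAc–MeOH, rt
Reagents that add atoms: none
Why: Hydrogenolysis of the benzyl ether frees the 2-OH alone, since methyl ethers, the MOM acetal and the dibenzofuran are inert and no halogen is left in the molecule.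

**Step 8**
Reactants: 11 1-fluoro-3,5-dimethoxybenzene
Product: 13 2-fluoro-4,6-dimethoxybenzaldehyde, via aryl iminium chloride 12 (not isolated)
Conditions: POCl3, DMF, 0 to 70 °C; then ice–water
Reagents that add atoms: N,N-dimethylformamide, CN(C)C=O; water, O
Why: Vilsmeier–Haack formylation attacks the position para to one OMe and ortho to the other OMe and to fluorine instead of the crowded site between the two OMe groups, the usual outcome for 5-halo-1,3-dimethoxybenzenes.

**Step 9**
Reactants: 13 2-fluoro-4,6-dimethoxybenzaldehyde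
Product: 14 3-bromo-2-fluoro-4,6-dimethoxybenzaldehyde
Conditions: NBS (1.05 equiv), MeCN, 0 °C to rt
Reagents that add atoms: N-bromosuccinimide, O=C1CCC(=O)N1Br
Why: Electrophilic aromatic bromination goes to C3, which is para to the 6-OMe, ortho to the 4-OMe and next to the small fluorine, and avoids C5 between the two OMe groups, in line with the halogenation pattern of 5-substituted 1,3-dimethoxybenzenes.

**Step 10**
Reactants: 10 3,7,9-trimethoxy-1-(methoxymethoxy)dibenzo[b,d]furan-2-ol; 14 3-bromo-2-fluoro-4,6-dimethoxybenzaldehyde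
Product: 15 3-bromo-4,6-dimethoxy-2-{[3,7,9-trimethoxy-1-(methoxymethoxy)dibenzo[b,d]furan-2-yl]oxy}benzaldehyde
Conditions: Cs2CO3, DMSO, 100 °C, Ar
Reagents that add atoms: none
Why: Nucleophilic aromatic substitution by addition–elimination, in which only the C–F carbon is ortho to the formyl acceptor (helped by the adjacent bromine and two meta OMe groups), the single free phenoxide fixes which dibenzofuran oxygen binds which ring A carbon, and the MOM group rules out a Smiles rearrangement.

**Step 11**
Reactants: 15 3-bromo-4,6-dimethoxy-2-{[3,7,9-trimethoxy-1-(methoxymethoxy)dibenzo[b,d]furan-2-yl]oxy}benzaldehyde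
Product: 17 2-(2-bromo-6-hydroxy-3,5-dimethoxyphenoxy)-3,7,9-trimethoxydibenzo[b,d]furan-1-ol, via ring A formate 16 (not isolated)
Conditions: mCPBA (1.2 equiv), CH2Cl2, 0 °C to rt; aq Na2SO3 wash; then HCl (cat.), MeOH, 45 °C
Reagents that add atoms: 3-chloroperoxybenzoic acid, OOC(=O)c1cccc(Cl)c1
Why: Baeyer–Villiger oxidation of the 2,4,6-trioxygenated benzaldehyde turns the spent activating group into the ring A hydroxyl, and acid methanolysis removes formate and MOM acetal together, at which point ring A is too electron-rich for a Smiles shift.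

**Step 12**
Reactants: 17 2-(2-bromo-6-hydroxy-3,5-dimethoxyphenoxy)-3,7,9-trimethoxydibenzo[b,d]furan-1-ol
Product: 18 pentamethoxy core phenol (17 after loss of HBr between the dibenzofuran 1-OH and the C–Br carbon, ring B closed, ring A hydroxyl free)
Conditions: CuI (20 mol%), N,N-dimethylglycine·HCl (40 mol%), Cs2CO3 (3.5 equiv), 1,4-dioxane (0.02 M), 100 °C, Ar
Reagents that add atoms: none
Why: Intramolecular Ullmann ether synthesis, in which only the dibenzofuran 1-phenoxide can reach the C–Br carbon (six-membered ring) while the ring A phenoxide sits meta to the bromine on the same ring and has no halide within reach, so dilution should suppress its intermolecular coupling.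

**Step 13**
Reactants: 19 4-hydroxy-6-methyl-2H-pyran-2-one (triacetic acid lactone)
Product: 20 4-bromo-6-methyl-2H-pyran-2-one
Conditions: n-Bu4NBr, P2O5, toluene, 100 °C
Reagents that add atoms: tetrabutylammonium bromide, CCCC[N+](CCCC)(CCCC)CCCC.[Br-]
Why: Dehydroxy-bromination of a vinylogous acid through its phosphate ester is an established preparation of this bromopyranone.

**Step 14**
Reactants: 18 pentamethoxy core phenol; 20 4-bromo-6-methyl-2H-pyran-2-one
Product: 21 4-(core-oxy)-6-methyl-2H-pyran-2-one
Conditions: Cs2CO3, MeCN, 50 °C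
Reagents that add atoms: none
Why: Addition–elimination at C4 of a vinylogous acyl bromide, a known way to 4-aryloxy-2-pyranones, asks the crowded phenoxide to meet only a flat trigonal carbon, and a bromide is preferred to a sulfonate because the latter could hand its sulfonyl group to the phenoxide.

**Step 15**
Reactants: 21 4-(core-oxy)-6-methyl-2H-pyran-2-one
Product: 24 5-(core-oxy)benzene-1,3-diol (pentamethyl ether of the target, ring E diol free), via open-chain keto ester 22 (not isolated), via cyclohexenedione 23 (not isolated)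
Conditions: Mg(OMe)2 (5 equiv), MeOH–toluene 1:4, 65 °C; then MeOH distilled off, 110 °C; 1 M HCl work-up
Reagents that add atoms: none
Why: Proposed new method: methoxide held on magnesium adds to the lactone carbonyl C2 of 21, the C2–O1 bond breaks, and keto ester 22 results as its magnesium dienolate with the ester and the acetonyl arm still cis on the double bond, as they were in the ring. The small equilibrium share of the terminal CH3 enolate attacks the ester carbonyl, methoxide leaves, and enedione 23 tautomerises irreversibly to the resorcinolate of 24, so that the methyl carbon and C2 form the new C3'–C4' bond while O1 and the carbonyl oxygen end as the C5' and C3' hydroxyls without any redox change. The closest known reaction type is the alkoxide-induced conversion of 4-methoxy-6-methyl-2-pyranone into 5-methoxyresorcinol by lactone opening and intramolecular Claisen condensation, and the opening of that pyranone by Mg(OMe)2 is known as well; new here is an aryloxy group, a possible leaving group, on C4. The single new ring closes in the 6-(enolendo)-exo-trig mode, which is favoured, and no stereocentre arises. The step needs attack at C2 and not at C4, where addition–elimination would expel the phenoxide of 18: magnesium binds the lactone carbonyl and hands over its own methoxide there, the ring A aryl group with oxygen substituents in both ortho positions stands across the pyranone plane and screens both faces of C4, and once the ring is open the resting dienolate has no electrophilic C3. Distilling methanol out of toluene keeps free methoxide low and pulls the condensation, which releases methanol, to completion.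

**Step 16**
Reactants: 24 5-(core-oxy)benzene-1,3-diol
Product: 25 target CNP0256302.0
Conditions: BBr3 (15 equiv), CH2Cl2, −78 °C to rt; then ice–water
Reagents that add atoms: none
Why: Lewis acid ether cleavage with BBr3 removes all five aryl methyl ethers by bromide attack on the methyl carbons, while the diaryl ether, dioxin and furan C–O bonds offer no sp3 carbon and persist.

**Compound list**
1 | 3,4-dihydroxy-5-methoxybenzaldehyde | O=Cc1cc(O)c(O)c(OC)c1 | starting material
2 | 4-(benzyloxy)-3-hydroxy-5-methoxybenzaldehyde | O=Cc1cc(O)c(OCc2ccccc2)c(OC)c1 | intermediate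
3 | 4-(benzyloxy)-2-bromo-3-hydroxy-5-methoxybenzaldehyde | O=Cc1cc(OC)c(OCc2ccccc2)c(O)c1Br | intermediate
4 | 4-(benzyloxy)-2-bromo-5-methoxy-3-(methoxymethoxy)benzaldehyde | O=Cc1cc(OC)c(OCc2ccccc2)c(OCOC)c1Br | intermediate
5 | 4-(benzyloxy)-2-bromo-5-methoxy-3-(methoxymethoxy)phenyl formate | O=COc1cc(OC)c(OCc2ccccc2)c(OCOC)c1Br | intermediate
6 | 4-(benzyloxy)-2-bromo-5-methoxy-3-(methoxymethoxy)phenol | Oc1cc(OC)c(OCc2ccccc2)c(OCOC)c1Br | intermediate
7 | (3,5-dimethoxyphenyl)boronic acid | COc1cc(OC)cc(B(O)O)c1 | starting material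
8 | 2-(benzyloxy)-4-bromo-5-(3,5-dimethoxyphenoxy)-1-methoxy-3-(methoxymethoxy)benzene | COc1cc(OC)cc(Oc2cc(OC)c(OCc3ccccc3)c(OCOC)c2Br)c1 | intermediate
9 | 2-(benzyloxy)-3,7,9-trimethoxy-1-(methoxymethoxy)dibenzo[b,d]furan | COc1cc(OC)c2c(c1)oc1cc(OC)c(OCc3ccccc3)c(OCOC)c12 | intermediate
10 | 3,7,9-trimethoxy-1-(methoxymethoxy)dibenzo[b,d]furan-2-ol | COc1cc(OC)c2c(c1)oc1cc(OC)c(O)c(OCOC)c12 | intermediate
11 | 1-fluoro-3,5-dimethoxybenzene | COc1cc(F)cc(OC)c1 | starting material
12 | (2-fluoro-4,6-dimethoxybenzylidene)dimethyliminium chloride | COc1cc(F)c(C=[N+](C)C)c(OC)c1.[Cl-] | intermediate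
13 | 2-fluoro-4,6-dimethoxybenzaldehyde | COc1cc(F)c(C=O)c(OC)c1 | intermediate
14 | 3-bromo-2-fluoro-4,6-dimethoxybenzaldehyde | COc1cc(OC)c(C=O)c(F)c1Br | intermediate
15 | 3-bromo-4,6-dimethoxy-2-{[3,7,9-trimethoxy-1-(methoxymethoxy)dibenzo[b,d]furan-2-yl]oxy}benzaldehyde | COc1cc(OC)c2c(c1)oc1cc(OC)c(Oc3c(Br)c(OC)cc(OC)c3C=O)c(OCOC)c12 | intermediate
16 | 3-bromo-4,6-dimethoxy-2-{[3,7,9-trimethoxy-1-(methoxymethoxy)dibenzo[b,d]furan-2-yl]oxy}phenyl formate | COc1cc(OC)c2c(c1)oc1cc(OC)c(Oc3c(Br)c(OC)cc(OC)c3OC=O)c(OCOC)c12 | intermediate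
17 | 2-(2-bromo-6-hydroxy-3,5-dimethoxyphenoxy)-3,7,9-trimethoxydibenzo[b,d]furan-1-ol | COc1cc(OC)c2c(c1)oc1cc(OC)c(Oc3c(Br)c(OC)cc(OC)c3O)c(O)c12 | intermediate
18 | pentamethoxy core phenol (rings A, B, C, F, D; ring A hydroxyl free) | Oc1c(OC)cc(OC)c2c1Oc1c(OC)cc3oc4cc(OC)cc(OC)c4c3c1O2 | intermediate
19 | 4-hydroxy-6-methyl-2H-pyran-2-one | Cc1cc(O)cc(=O)o1 | starting material
20 | 4-bromo-6-methyl-2H-pyran-2-one | Cc1cc(Br)cc(=O)o1 | intermediate
21 | 4-(core-oxy)-6-methyl-2H-pyran-2-one | Cc1cc(Oc2c(OC)cc(OC)c3c2Oc2c(OC)cc4oc5cc(OC)cc(OC)c5c4c2O3)cc(=O)o1 | intermediate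
22 | methyl (2E)-3-(core-oxy)-5-oxohex-2-enoate | COC(=O)/C=C(\CC(C)=O)Oc1c(OC)cc(OC)c2c1Oc1c(OC)cc3oc4cc(OC)cc(OC)c4c3c1O2 | intermediate
23 | 5-(core-oxy)cyclohex-4-ene-1,3-dione | O=C1C=C(Oc2c(OC)cc(OC)c3c2Oc2c(OC)cc4oc5cc(OC)cc(OC)c5c4c2O3)CC(=O)C1 | intermediate
24 | 5-(core-oxy)benzene-1,3-diol | Oc1cc(O)cc(Oc2c(OC)cc(OC)c3c2Oc2c(OC)cc4oc5cc(OC)cc(OC)c5c4c2O3)c1 | intermediate
25 | CNP0256302.0 | Oc1cc(O)cc(Oc2c(O)cc(O)c3c2Oc2c(O)cc4oc5cc(O)cc(O)c5c4c2O3)c1 | target

**Step count**
Total step count: 16.
Longest linear sequence: 13 steps (1–7, 10–12, 14–16).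

**Steps most likely to fail**

Step 15.
- What may go wrong: methoxide may add to the aryloxy-bearing C4 and release the phenoxide of 18, which would be recoverable. The sequence may also stall at the open-chain stage, because the dienolate is a resting state and the enoate can lose its cis geometry.
- Fallback (known chemistry): it sets out from 18. An Ullmann ether synthesis with purchased 1-iodo-3,5-dimethoxybenzene (CuI, picolinic acid, K3PO4, DMSO, 100 °C) should give the heptamethyl ether of the target F1. BBr3 in CH2Cl2 then cleaves all seven methyl ethers, and the route is rejoined at 25.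

Step 12.
- What may go wrong: oxidative addition at the crowded, electron-rich C–Br bond may be slow. The free ring A phenoxide may tie up copper or be oxidised by traces of air. Protodebromination or intermolecular etherification may take over.
- Fallback: it sets out from 15. Baeyer–Villiger oxidation through 16, with K2CO3/MeOH in place of acid, keeps the MOM group and gives the MOM-protected ring A phenol F2. BnBr/K2CO3 in DMF gives the ring A benzyl ether F3. HCl in MeOH frees the dibenzofuran hydroxyl in the bromo phenol benzyl ether F4. Ring B is then closed on this single phenol by Pd-catalysed C–O coupling (Pd(OAc)2, t-BuXPhos, K3PO4, toluene, 100 °C) to the core benzyl ether F5. Hydrogenolysis (H2, Pd/C) rejoins the route at 18.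

Step 10.
- What may go wrong: substitution between a phenoxide and a fluoride that each carry two ortho substituents may be too slow for a formyl acceptor weakened by two methoxy donors, and the aldehyde may erode at the temperature required.
- Fallback: it changes the activating group to nitro and sets out from 11 and 10. NBS converts 11 into 2-bromo-1-fluoro-3,5-dimethoxybenzene F6. Nitration (HNO3, AcOH, 0 °C) gives 3-bromo-2-fluoro-4,6-dimethoxy-1-nitrobenzene F7. This should react with 10 (Cs2CO3, DMF, rt to 40 °C) to give the nitro diaryl ether F8. Fe/NH4Cl reduces it to the aniline F9. NaNO2 in aqueous H2SO4 at 0 °C gives the diazonium hydrogensulfate F10. Sandmeyer-type hydroxylation (Cu2O, Cu(NO3)2, water) replaces N2 by OH while the acid cleaves the MOM acetal, and the route is rejoined at 17.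

**Further compounds**
F1 | step 15 | heptamethyl ether of the target | COc1cc(OC)cc(Oc2c(OC)cc(OC)c3c2Oc2c(OC)cc4oc5cc(OC)cc(OC)c5c4c2O3)c1
F2 | step 12 | 3-bromo-4,6-dimethoxy-2-{[3,7,9-trimethoxy-1-(methoxymethoxy)dibenzo[b,d]furan-2-yl]oxy}phenol | COc1cc(OC)c2c(c1)oc1cc(OC)c(Oc3c(Br)c(OC)cc(OC)c3O)c(OCOC)c12
F3 | step 12 | 2-[2-(benzyloxy)-6-bromo-3,5-dimethoxyphenoxy]-3,7,9-trimethoxy-1-(methoxymethoxy)dibenzo[b,d]furan | COc1cc(OC)c2c(c1)oc1cc(OC)c(Oc3c(Br)c(OC)cc(OC)c3OCc4ccccc4)c(OCOC)c12
F4 | step 12 | 2-[2-(benzyloxy)-6-bromo-3,5-dimethoxyphenoxy]-3,7,9-trimethoxydibenzo[b,d]furan-1-ol | COc1cc(OC)c2c(c1)oc1cc(OC)c(Oc3c(Br)c(OC)cc(OC)c3OCc4ccccc4)c(O)c12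
F5 | step 12 | benzyl ether of core phenol 18 | COc1cc(OC)c2c(c1)oc1cc(OC)c3Oc4c(OCc5ccccc5)c(OC)cc(OC)c4Oc3c12
F6 | step 10 | 2-bromo-1-fluoro-3,5-dimethoxybenzene | COc1cc(OC)c(Br)c(F)c1
F7 | step 10 | 3-bromo-2-fluoro-4,6-dimethoxy-1-nitrobenzene | COc1cc(OC)c([N+](=O)[O-])c(F)c1Br
F8 | step 10 | 2-(2-bromo-3,5-dimethoxy-6-nitrophenoxy)-3,7,9-trimethoxy-1-(methoxymethoxy)dibenzo[b,d]furan | COc1cc(OC)c2c(c1)oc1cc(OC)c(Oc3c(Br)c(OC)cc(OC)c3[N+](=O)[O-])c(OCOC)c12
F9 | step 10 | 3-bromo-4,6-dimethoxy-2-{[3,7,9-trimethoxy-1-(methoxymethoxy)dibenzo[b,d]furan-2-yl]oxy}aniline | COc1cc(OC)c2c(c1)oc1cc(OC)c(Oc3c(Br)c(OC)cc(OC)c3N)c(OCOC)c12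
F10 | step 10 | diazonium hydrogensulfate of F9 | COc1cc(OC)c2c(c1)oc1cc(OC)c(Oc3c(Br)c(OC)cc(OC)c3[N+]#N)c(OCOC)c12.OS([O-])(=O)=O
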